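**Plan**

- Prostanoid numbering is used (C1 = ester carbon, ring = C8–C12, octenyl chain = C13–C20). The retrosynthesis cuts C12–C13 (ring carbinol carbon to the allylic CH2), C7=C8 (aldol condensation), C5=C6 (cross-metathesis), C10–Br and the O-acetyl bond.
- Enabling feature: in ring C8–C12 the carbonyl carbon C9 and the carbinol carbon C12 face each other across C10=C11, so their oxidation levels can be exchanged. C12 becomes the ketone and C9 a temporary silyl-protected carbinol, as in (R)-4-silyloxycyclopent-2-enone. C13 is the unsubstituted terminus of a (Z)-oct-2-enyl anion, which oct-1-ene supplies directly.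
- Forward order: allyl anion addition at C12; desilylation and oxidation at C9 (helper removed); epoxide/bromide sequence for C10–Br; aldol at C8 with the C1–C7 enal; acetylation with elimination.
- Stereochemistry: C12 from addition anti to the C9 silyloxy group, which is then oxidised away; 14Z from the endo preference of the 2-alkenylpotassium; 5E from metathesis; 7E from thermodynamically controlled elimination.

Key step: step 1

Remark on the chemistry: silyl ether 2 is taken to be a commercially available enantiopure building block.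

**Route**

Step 1
Reactants: 1 oct-1-ene; 2 (4R)-4-[(tert-butyldimethylsilyl)oxy]cyclopent-2-en-1-one
Product: 5 (1S,4R)-4-[(tert-butyldimethylsilyl)oxy]-1-[(2Z)-oct-2-en-1-yl]cyclopent-2-en-1-ol, via (2Z)-oct-2-en-1-ylpotassium 3 (not isolated), via (2Z)-oct-2-en-1-ylcerium dichloride 4 (not isolated)
Conditions: 1 (3 equiv), n-BuLi/KOt-Bu (2 equiv each), THF–hexane, −50 °C, aged until endo equilibration is complete; anhydrous CeCl3 (2.2 equiv), THF, −78 °C; then 2 (1 equiv), −78 °C; aq NH4Cl
Reagents that add atoms: none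
Why: Superbase metalation of 1 at the allylic C–H gives 2-octenylpotassium 3, whose endo (Z) form is thermodynamically preferred, and transmetalation to trivalent cerium at −78 °C holds this geometry in 4, which adds through its unsubstituted terminus (future C13) to the C12 carbonyl of 2 in a 1,2 sense. The closest known reaction type is the terminus-selective 1,2-addition of 2-alkenylcerium reagents to enals and ketones, combined with the endo-selective metalation of 1-alkenes. No ring is closed. The new stereocentre C12 is controlled by the C9 silyloxy group, which shields one face of the flat cyclopentenone so that C13 enters anti to it and the new hydroxyl ends up cis to the silyloxy group. The step needs α over γ attack, 1,2 over 1,4 addition, retention of the Z olefin and no β-elimination of silanolate; the hindered ketone and the oxophilic, weakly basic cerium reagent kept at −78 °C should secure these.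

Step 2
Reactants: 5 (1S,4R)-4-[(tert-butyldimethylsilyl)oxy]-1-[(2Z)-oct-2-en-1-yl]cyclopent-2-en-1-ol
Product: 6 (1S,4R)-1-[(2Z)-oct-2-en-1-yl]cyclopent-2-ene-1,4-diol
Conditions: Bu4NF (1.2 equiv), THF, 0 °C → rt
Reagents that add atoms: none
Why: Fluoride-mediated silyl ether cleavage should free the C9 hydroxyl under non-acidic conditions that spare the tertiary allylic alcohol and the Z olefin.

Step 3
Reactants: 6 (1S,4R)-1-[(2Z)-oct-2-en-1-yl]cyclopent-2-ene-1,4-diol
Product: 7 (4S)-4-hydroxy-4-[(2Z)-oct-2-en-1-yl]cyclopent-2-en-1-one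
Conditions: activated MnO2 (excess), CH2Cl2, rt
Reagents that add atoms: none
Why: Allylic alcohol oxidation with MnO2 should convert only the secondary C9 carbinol into the ketone, which removes the temporary stereocentre while the non-oxidisable tertiary C12 centre stays fixed.

Step 4
Reactants: 7 (4S)-4-hydroxy-4-[(2Z)-oct-2-en-1-yl]cyclopent-2-en-1-one
Product: 8 (1S,4S,5R)-4-hydroxy-4-[(2Z)-oct-2-en-1-yl]-6-oxabicyclo[3.1.0]hexan-2-one
Conditions: H2O2 (30% aq), NaOH (cat.), MeOH, −20 → 0 °C, short reaction time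
Reagents that add atoms: hydrogen peroxide, OO
Why: Weitz–Scheffer nucleophilic epoxidation should attack only the electron-poor C10=C11 bond and leave the isolated C14=C15 olefin alone; hydroperoxide is expected to enter anti to the octenyl chain (epoxide cis to the hydroxyl, as drawn), and both new centres are erased in step 5, so their configuration is of no consequence.

Step 5
Reactants: 8 (1S,4S,5R)-4-hydroxy-4-[(2Z)-oct-2-en-1-yl]-6-oxabicyclo[3.1.0]hexan-2-one
Product: 11 (4S)-2-bromo-4-hydroxy-4-[(2Z)-oct-2-en-1-yl]cyclopent-2-en-1-one, via bromohydrin 9 (not isolated), via bromohydrin mesylate 10 (not isolated)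
Conditions: MgBr2·OEt2 (1.5 equiv), CH2Cl2–Et2O, −20 → 0 °C; then Et3N (5 equiv), MsCl (1.5 equiv), 0 °C → rt
Reagents that add atoms: magnesium bromide (as its diethyl etherate), Br[Mg]Br
Why: Chelation-assisted SN2 opening of the α,β-epoxy ketone by bromide at C10 (α to the carbonyl; C11 is neopentylic) should give bromohydrin 9, and sulfonylation of the secondary C11 oxygen followed by E1cB loss of mesylate should give the α-bromoenone (the known epoxy ketone to α-haloenone conversion), while the tertiary C12 hydroxyl is neither sulfonylated nor able to leave under these basic conditions.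

Step 6
Reactants: 12 methyl hex-5-enoate; 13 (2E)-but-2-enal
Product: 14 methyl (5E)-7-oxohept-5-enoate
Conditions: 13 (3 equiv), second-generation Hoveyda–Grubbs catalyst RuCl2(H2IMes)(=CH-C6H4-2-Oi-Pr) (2 mol%), CH2Cl2, 40 °C
Reagents that add atoms: none
Why: Olefin cross-metathesis of a terminal olefin with an excess of the electron-poor enal partner should favour the cross product and give the E enal under thermodynamic control.

Step 7
Reactants: 11 (4S)-2-bromo-4-hydroxy-4-[(2Z)-oct-2-en-1-yl]cyclopent-2-en-1-one; 14 methyl (5E)-7-oxohept-5-enoate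
Product: 16 methyl (5E)-7-[(5S)-3-bromo-5-hydroxy-5-[(2Z)-oct-2-en-1-yl]-2-oxocyclopent-3-en-1-yl]-7-hydroxyhept-5-enoate (mixture of C7/C8 epimers), via dilithium alkoxide dienolate 15 (not isolated)
Conditions: LiN(i-Pr)2 (2.2 equiv), THF, −78 °C; then 14 (1.3 equiv), −78 °C; AcOH quench at −78 °C
Reagents that add atoms: none
Why: Kinetic α'-deprotonation at C8 should give alkoxide dienolate 15 (the C12 alkoxide cannot be expelled, since that would create a cyclopentadienone), which should add 1,2 to the enal in a directed aldol addition at −78 °C without touching the methyl ester; the C7 and C8 centres are removed in step 8.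

Step 8
Reactants: 16 methyl (5E)-7-[(5S)-3-bromo-5-hydroxy-5-[(2Z)-oct-2-en-1-yl]-2-oxocyclopent-3-en-1-yl]-7-hydroxyhept-5-enoate
Product: 19 methyl (5E,7E)-7-[(5R)-5-acetoxy-3-bromo-5-[(2Z)-oct-2-en-1-yl]-2-oxocyclopent-3-en-1-ylidene]hept-5-enoate, via C7 acetate 17 (not isolated), via dienone alcohol 18 (not isolated)
Conditions: Ac2O (6 equiv), DMAP (1 equiv), Et3N (6 equiv), CH2Cl2, 0 °C → rt
Reagents that add atoms: acetic anhydride, CC(=O)OC(C)=O
Why: DMAP-catalysed acetylation of the C7 hydroxyl followed by E1cB loss of acetate should give the thermodynamically preferred 7E cross-conjugated dienone 18 (C6 anti to the C9 carbonyl; endocyclic elimination toward C12 is blocked because it would form a cyclopentadienone), and the tertiary C12 hydroxyl should then be acetylated under the same conditions without change at carbon.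

**Compound list**

1 | oct-1-ene | C=CCCCCCC | starting material
2 | (4R)-4-[(tert-butyldimethylsilyl)oxy]cyclopent-2-en-1-one | O=C1C=C[C@H](O[Si](C)(C)C(C)(C)C)C1 | starting material
3 | (2Z)-oct-2-en-1-ylpotassium (endo form, formed in the flask) | CCCCC/C=C\[CH2-].[K+] | intermediate
4 | (2Z)-oct-2-en-1-ylcerium dichloride (formed in the flask) | CCCCC/C=C\C[Ce](Cl)Cl | intermediate
5 | (1S,4R)-4-[(tert-butyldimethylsilyl)oxy]-1-[(2Z)-oct-2-en-1-yl]cyclopent-2-en-1-ol | CCCCC/C=C\C[C@@]1(O)C=C[C@H](O[Si](C)(C)C(C)(C)C)C1 | intermediate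
6 | (1S,4R)-1-[(2Z)-oct-2-en-1-yl]cyclopent-2-ene-1,4-diol | CCCCC/C=C\C[C@@]1(O)C=C[C@H](O)C1 | intermediate
7 | (4S)-4-hydroxy-4-[(2Z)-oct-2-en-1-yl]cyclopent-2-en-1-one | CCCCC/C=C\C[C@@]1(O)C=CC(=O)C1 | intermediate
8 | (1S,4S,5R)-4-hydroxy-4-[(2Z)-oct-2-en-1-yl]-6-oxabicyclo[3.1.0]hexan-2-one (epoxide cis to the hydroxyl) | CCCCC/C=C\C[C@@]1(O)[C@@H]2O[C@@H]2C(=O)C1 | intermediate
9 | (2R,3S,4S)-2-bromo-3,4-dihydroxy-4-[(2Z)-oct-2-en-1-yl]cyclopentan-1-one (formed in the flask as its magnesium alkoxide) | CCCCC/C=C\C[C@@]1(O)[C@H](O)[C@@H](Br)C(=O)C1 | intermediate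
10 | (2R,3S,4S)-2-bromo-4-hydroxy-3-(methanesulfonyloxy)-4-[(2Z)-oct-2-en-1-yl]cyclopentan-1-one (formed in the flask) | CCCCC/C=C\C[C@@]1(O)[C@H](OS(C)(=O)=O)[C@@H](Br)C(=O)C1 | intermediate
11 | (4S)-2-bromo-4-hydroxy-4-[(2Z)-oct-2-en-1-yl]cyclopent-2-en-1-one | CCCCC/C=C\C[C@@]1(O)C=C(Br)C(=O)C1 | intermediate
12 | methyl hex-5-enoate | C=CCCCC(=O)OC | starting material
13 | (2E)-but-2-enal | C/C=C/C=O | starting material
14 | methyl (5E)-7-oxohept-5-enoate | O=C/C=C/CCCC(=O)OC | intermediate
15 | dilithium (3S)-5-bromo-3-oxido-3-[(2Z)-oct-2-en-1-yl]cyclopenta-1,4-dien-1-olate (formed in the flask) | CCCCC/C=C\C[C@@]1([O-])C=C(Br)C([O-])=C1.[Li+].[Li+] | intermediate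
16 | methyl (5E)-7-[(5S)-3-bromo-5-hydroxy-5-[(2Z)-oct-2-en-1-yl]-2-oxocyclopent-3-en-1-yl]-7-hydroxyhept-5-enoate (epimers at C7 and C8) | CCCCC/C=C\C[C@@]1(O)C=C(Br)C(=O)C1C(O)/C=C/CCCC(=O)OC | intermediate
17 | methyl (5E)-7-acetoxy-7-[(5S)-3-bromo-5-hydroxy-5-[(2Z)-oct-2-en-1-yl]-2-oxocyclopent-3-en-1-yl]hept-5-enoate (formed in the flask) | CCCCC/C=C\C[C@@]1(O)C=C(Br)C(=O)C1C(OC(C)=O)/C=C/CCCC(=O)OC | intermediate
18 | methyl (5E,7E)-7-[(5R)-3-bromo-5-hydroxy-5-[(2Z)-oct-2-en-1-yl]-2-oxocyclopent-3-en-1-ylidene]hept-5-enoate (formed in the flask) | CCCCC/C=C\C[C@@]1(O)C=C(Br)C(=O)/C1=C/C=C/CCCC(=O)OC | intermediate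
19 | methyl (5E,7E)-7-[(5R)-5-acetoxy-3-bromo-5-[(2Z)-oct-2-en-1-yl]-2-oxocyclopent-3-en-1-ylidene]hept-5-enoate | CCCCC/C=C\C[C@@]1(OC(C)=O)C=C(Br)C(=O)/C1=C/C=C/CCCC(=O)OC | target

**Step count and risks**

Total steps: 8. Longest linear sequence: 7 steps (steps 1, 2, 3, 4, 5, 7, 8); step 6 is a one-step side branch.

Steps most likely to fail:

1. Step 1. The allyl reagent may attack through its substituted terminus, the Z geometry may be lost by torsional isomerisation of the allylmetal, or facial discrimination at the ketone may be insufficient. The fallback sets out from 2 and returns at 5. It makes the C12–C13 bond with a two-carbon enolate and the olefin by a Wittig reaction. The lithium enolate of ethyl acetate F1 (from ethyl acetate and LiN(i-Pr)2, THF, −78 °C, with CeCl3) should add to 2 anti to the silyloxy group and give ethyl 2-[(1R,4R)-4-[(tert-butyldimethylsilyl)oxy]-1-hydroxycyclopent-2-en-1-yl]acetate F2. Reduction with i-Bu2AlH (CH2Cl2, −78 °C) should give 2-[(1R,4R)-4-[(tert-butyldimethylsilyl)oxy]-1-hydroxycyclopent-2-en-1-yl]acetaldehyde F3. Olefination with hexylidenetriphenylphosphorane F4 (from hexyltriphenylphosphonium bromide and NaN(SiMe3)2, THF, −78 °C → rt, ylide in excess to cover the free hydroxyl) should give 5 with the Z olefin.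

2. Step 5. At the epoxy ketol stage the tertiary C12 hydroxyl may be lost by dehydration toward C8, the ring may open by retro-aldol cleavage, or elimination of the C11 oxygen may be incomplete. The fallback sets out from 7 and returns at 11, avoiding the epoxide by protecting the chain olefin as its dibromide. Bromine (2 equiv, CH2Cl2, −78 °C) should add to both the enone and the chain olefin and give (4R)-2,3-dibromo-4-(2,3-dibromooctyl)-4-hydroxycyclopentan-1-one F5. Et3N (0 °C) should remove HBr from the ring dibromide only and give (4R)-2-bromo-4-(2,3-dibromooctyl)-4-hydroxycyclopent-2-en-1-one F6. NaI in acetone should then regenerate the Z olefin by anti debromination of the threo dibromide (anti addition followed by anti elimination), giving 11.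

3. Step 7. The brominated dienolate may fragment or decompose, or it may deprotonate the enal at the γ-position instead of adding to it. The fallback sets out from 11 and returns at 16, replacing the lithium aldol by a Mukaiyama aldol. Silylation of both oxygens (Me3SiOTf, Et3N, CH2Cl2, −78 → 0 °C) should give (5S)-3-bromo-5-[(2Z)-oct-2-en-1-yl]-2,5-bis[(trimethylsilyl)oxy]cyclopenta-1,3-diene F7. Addition to 14 promoted by BF3·OEt2 (CH2Cl2, −78 °C) should give methyl (5E)-7-[(5S)-3-bromo-5-[(2Z)-oct-2-en-1-yl]-2-oxo-5-[(trimethylsilyl)oxy]cyclopent-3-en-1-yl]-7-hydroxyhept-5-enoate F8. K2CO3 in methanol at 0 °C should remove the remaining silyl group and give 16.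

**Further compounds**

F1 | step 1 | lithium enolate of ethyl acetate | C=C([O-])OCC.[Li+]
F2 | step 1 | ethyl 2-[(1R,4R)-4-[(tert-butyldimethylsilyl)oxy]-1-hydroxycyclopent-2-en-1-yl]acetate | CCOC(=O)C[C@@]1(O)C=C[C@H](O[Si](C)(C)C(C)(C)C)C1
F3 | step 1 | 2-[(1R,4R)-4-[(tert-butyldimethylsilyl)oxy]-1-hydroxycyclopent-2-en-1-yl]acetaldehyde | O=CC[C@@]1(O)C=C[C@H](O[Si](C)(C)C(C)(C)C)C1
F4 | step 1 | hexylidenetriphenylphosphorane | CCCCCC=P(c1ccccc1)(c1ccccc1)c1ccccc1
F5 | step 5 | (4R)-2,3-dibromo-4-(2,3-dibromooctyl)-4-hydroxycyclopentan-1-one (diastereomers at the CHBr centres) | CCCCCC(Br)C(Br)C[C@@]1(O)C(Br)C(Br)C(=O)C1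
F6 | step 5 | (4R)-2-bromo-4-(2,3-dibromooctyl)-4-hydroxycyclopent-2-en-1-one (threo dibromide in the chain) | CCCCCC(Br)C(Br)C[C@@]1(O)C=C(Br)C(=O)C1
F7 | step 7 | (5S)-3-bromo-5-[(2Z)-oct-2-en-1-yl]-2,5-bis[(trimethylsilyl)oxy]cyclopenta-1,3-diene | CCCCC/C=C\C[C@@]1(O[Si](C)(C)C)C=C(Br)C(O[Si](C)(C)C)=C1
F8 | step 7 | methyl (5E)-7-[(5S)-3-bromo-5-[(2Z)-oct-2-en-1-yl]-2-oxo-5-[(trimethylsilyl)oxy]cyclopent-3-en-1-yl]-7-hydroxyhept-5-enoate | CCCCC/C=C\C[C@@]1(O[Si](C)(C)C)C=C(Br)C(=O)C1C(O)/C=C/CCCC(=O)OC
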